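Ring D of the target (O1', C2', C3', C4', C4a', C8a') is disconnected as a hetero-Diels–Alder adduct: the B-ring ortho-quinone methide O1'=C8a'–C4a'=C4' plus the C2'=C3' alkene of an isobutenylboronate, boron standing in for the C3' hydroxyl. One acid-catalysed operation forms C4'–C3' and O1'–C2', closes ring D and sets C3' (S). Its precursor is a salicyl alcohol, 3-(benzyloxy)-5-bromo-2-hydroxybenzyl alcohol: free phenol and primary benzylic alcohol for the quinone methide, benzyl on the future O8', bromine at the future C6'. Stereoretentive C–B oxidation, borylation of the bromide, rhodium-catalysed asymmetric addition to 5,7-bis(benzyloxy)chromone (sets C2) and hydrogenolysis finish the synthesis.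

Key step: step 4

Remark: primed locants denote the 2,2-dimethylchroman unit (rings B and D), unprimed locants the flavanone (rings A and C); the C3' boronate and the C3' alcohol are both S, because oxidation with retention swaps the lowest-ranked heavy substituent (B) for the highest (O).
Assumption: the sense of induction of the chiral catalyst in step 9 is assigned by analogy, while in step 4 whichever catalyst antipode delivers 8 as drawn is taken; in each case the sense is to be confirmed in the first run, and both antipodes of each catalyst are available.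

Step 1
Reactants: 1 2-(benzyloxy)phenol; 2 formaldehyde (used as paraformaldehyde)
Product: 3 3-(benzyloxy)-2-hydroxybenzaldehyde
Conditions: MgCl2 (2 equiv), Et3N (2 equiv), (CH2O)n (3 equiv), THF, reflux; then 1 M HCl
Reagents that add atoms: none
Why: Casnati–Skattebøl ortho-formylation, in which the magnesium phenoxide directs formaldehyde to the only free ortho position and a second equivalent of formaldehyde oxidises the benzylic alkoxide to the aldehyde, the benzyl ether being inert.

Step 2
Reactants: 3 3-(benzyloxy)-2-hydroxybenzaldehyde
Product: 4 3-(benzyloxy)-5-bromo-2-hydroxybenzaldehyde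
Conditions: NBS (1.05 equiv), MeCN, 0 °C to rt, dark
Reagents that add atoms: N-bromosuccinimide, O=C1CCC(=O)N1Br
Why: Electrophilic aromatic bromination in which the hydroxyl group (para) and the formyl group (meta) both direct to C5, as in the bromination of ortho-vanillin, so the regiochemistry should be clean.

Step 3
Reactants: 4 3-(benzyloxy)-5-bromo-2-hydroxybenzaldehyde
Product: 5 3-(benzyloxy)-5-bromo-2-hydroxybenzyl alcohol
Conditions: NaBH4, THF/MeOH, 0 °C; then aq. NH4Cl
Reagents that add atoms: none
Why: Chemoselective borohydride reduction of the aldehyde, which leaves the aryl bromide and the benzyl ether untouched and gives a salicyl alcohol that is stable to the neutral work-up.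

Step 4
Reactants: 5 3-(benzyloxy)-5-bromo-2-hydroxybenzyl alcohol; 6 2-methylprop-1-enylboronic acid pinacol ester
Product: 8 2-[(3S)-8-(benzyloxy)-6-bromo-2,2-dimethylchroman-3-yl]-4,4,5,5-tetramethyl-1,3,2-dioxaborolane, via ortho-quinone methide 7 (not isolated)
Conditions: N-triflylphosphoramide of 3,3'-bis(2,4,6-triisopropylphenyl)-BINOL (10 mol %, enantiomer giving the 3S boronate), 6 (3 equiv), 5 Å MS, toluene/CH2Cl2 (3:1), 0 °C to rt, 5 added over 6 h
Reagents that add atoms: none
Why: Proposed new method: the strong chiral acid protonates the benzylic hydroxyl of 5 and, pushed by the phenol oxygen, expels water to give the ion-paired ortho-quinone methide 7, whose electrophilic methylene carbon bonds to the boron-bearing alkene carbon of 6 because the positive charge then builds up on the tertiary carbon (two methyl groups plus hyperconjugation from the adjacent C–B bond), and the phenol oxygen collapses onto that carbon in the same asynchronous inverse-demand [4+2] event. The closest known reaction types are chiral Brønsted acid-catalysed hetero-Diels–Alder reactions of in situ ortho-quinone methides with enol ethers, vinyl sulfides, enamides and styrenes, and cycloadditions in which an alkenyl pinacolboronate serves as the 2π partner and keeps its boron; what is new is an alkenylboronate as dienophile for an ortho-quinone methide with retention of boron, where known additions of alkenylboronates to ortho-quinone methides transfer the alkenyl group and lose boron. Ring D closes as the six-membered ring of this intermolecular cycloaddition, C4'–C3' leading and O1'–C2' following, with no separate cyclisation step. C3' is the only new stereocentre and is set by catalyst control: the phosphoramide anion stays hydrogen-bonded to the quinone methide oxygen, and its 3,3'-aryl pocket admits only one face of the Me2C=CH–B unit, hydrogen and the bulky dioxaborolane on C3' being the groups it tells apart. The step needs regioselectivity (secured by the gem-dimethyl terminus), retention of boron over loss to the prenylphenol (secured by the hindered, weakly Lewis-acidic pinacol ester, by sieves that take up the water set free, and by the phenol oxygen sitting ready for six-membered closure) and freedom from self-condensation (every position ortho or para to the phenol oxygen of 5 is substituted, and 5 is added slowly to excess 6). An N-triflylphosphoramide replaces a plain phosphoric acid because the primary benzylic alcohol of 5, with bromine and benzyloxy both meta to it, should ionise too slowly under the weaker acid, while it is still not acidic enough to protonate and deborylate 6 at a competitive rate.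

Step 5
Reactants: 8 2-[(3S)-8-(benzyloxy)-6-bromo-2,2-dimethylchroman-3-yl]-4,4,5,5-tetramethyl-1,3,2-dioxaborolane
Product: 9 (3S)-8-(benzyloxy)-6-bromo-2,2-dimethylchroman-3-ol
Conditions: NaBO3·4H2O (5 equiv), THF/H2O (1:1), rt
Reagents that add atoms: sodium perborate, [Na+].[Na+].O[B-]1(O)OO[B-](O)(O)OO1
Why: Perborate oxidation of a secondary alkyl pinacolboronate, in which C3' migrates from boron to oxygen with retention (as in hydroboration–oxidation of cyclic enol ethers, which pass through the same β-oxygenated arrangement), the weakly basic oxidant being chosen to disfavour β-elimination of the aryloxide.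

Step 6
Reactants: 9 (3S)-8-(benzyloxy)-6-bromo-2,2-dimethylchroman-3-ol
Product: 10 [(3S)-8-(benzyloxy)-3-hydroxy-2,2-dimethylchroman-6-yl]boronic acid
Conditions: Pd(OAc)2 (2 mol %), XPhos (4 mol %), B2(OH)4 (2 equiv), KOAc (3 equiv), EtOH, 80 °C; then dilute aq. HCl
Reagents that add atoms: tetrahydroxydiboron, OB(O)B(O)O
Why: Miyaura-type palladium-catalysed borylation of an unhindered aryl bromide with tetrahydroxydiboron, which gives the boronic acid directly, tolerates the free secondary alcohol and the benzyl ether, and does not touch C3'.

Step 7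
Reactants: 11 2,4,6-trihydroxyacetophenone
Product: 12 1-[2,4-bis(benzyloxy)-6-hydroxyphenyl]ethan-1-one
Conditions: BnBr (2.1 equiv), K2CO3 (2.2 equiv), DMF, rt
Reagents that add atoms: benzyl bromide, BrCc1ccccc1
Why: Williamson etherification in which the two hydroxyls that are not hydrogen-bonded to the acetyl carbonyl react first, so two equivalents of benzyl bromide leave the chelated ortho-hydroxyl free.

Step 8
Reactants: 12 1-[2,4-bis(benzyloxy)-6-hydroxyphenyl]ethan-1-one
Product: 14 5,7-bis(benzyloxy)-4H-chromen-4-one, via enaminone 13 (not isolated)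
Conditions: Me2NCH(OMe)2 (2 equiv), toluene, 95 °C; then conc. HCl, CH2Cl2, rt
Reagents that add atoms: N,N-dimethylformamide dimethyl acetal, COC(OC)N(C)C
Why: Enaminone route to chromones, in which condensation of the methyl ketone with the formamide acetal gives the enaminone and acid then promotes conjugate addition of the phenol and loss of dimethylamine to close the pyranone ring.

Step 9
Reactants: 10 [(3S)-8-(benzyloxy)-3-hydroxy-2,2-dimethylchroman-6-yl]boronic acid; 14 5,7-bis(benzyloxy)-4H-chromen-4-one
Product: 15 (2S)-5,7-bis(benzyloxy)-2-[(3S)-8-(benzyloxy)-3-hydroxy-2,2-dimethylchroman-6-yl]chroman-4-one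
Conditions: [RhCl(C2H4)2]2 (2.5 mol %), (S,S)-Ph-bod* [(1S,4S)-2,5-diphenylbicyclo[2.2.2]octa-2,5-diene] (5.5 mol %), aq. KOH (0.2 equiv), 1,4-dioxane/H2O (10:1), 30 °C; 14 (1.5 equiv)
Reagents that add atoms: none
Why: Hayashi–Miyaura rhodium-catalysed asymmetric 1,4-addition, in which the aryl–rhodium species from 10 inserts the C2=C3 bond of the chromone and water protonates the rhodium enolate, the C2-symmetric diene choosing the face of C2 so that the new centre is set as 2S under catalyst control (the remote C3' centre should have no influence), while the mild, nearly neutral medium avoids opening of ring C to the chalcone.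

Step 10
Reactants: 15 (2S)-5,7-bis(benzyloxy)-2-[(3S)-8-(benzyloxy)-3-hydroxy-2,2-dimethylchroman-6-yl]chroman-4-one
Product: 16 sigmoidin D, (2S)-5,7-dihydroxy-2-[(3S)-3,8-dihydroxy-2,2-dimethylchroman-6-yl]chroman-4-one
Conditions: H2 (1 atm), 10% Pd/C, EtOAc/MeOH (1:1), rt, stopped at full conversion
Reagents that add atoms: none
Why: Hydrogenolysis of three aryl benzyl ethers over palladium on carbon in neutral medium, which should spare the ketone and (with a short reaction time) the benzylic C2–O1 bond and cannot epimerise C2 or C3' because no base is present.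

Compound list
1 | 2-(benzyloxy)phenol | Oc1ccccc1OCc1ccccc1 | starting material
2 | formaldehyde (as paraformaldehyde) | C=O | starting material
3 | 3-(benzyloxy)-2-hydroxybenzaldehyde | O=Cc1cccc(OCc2ccccc2)c1O | intermediate
4 | 3-(benzyloxy)-5-bromo-2-hydroxybenzaldehyde | O=Cc1cc(Br)cc(OCc2ccccc2)c1O | intermediate
5 | 3-(benzyloxy)-5-bromo-2-hydroxybenzyl alcohol | OCc1cc(Br)cc(OCc2ccccc2)c1O | intermediate
6 | 2-methylprop-1-enylboronic acid pinacol ester | CC(C)=CB1OC(C)(C)C(C)(C)O1 | starting material
7 | 2-(benzyloxy)-4-bromo-6-methylidenecyclohexa-2,4-dien-1-one (ortho-quinone methide, formed in situ) | C=C1C=C(Br)C=C(OCc2ccccc2)C1=O | intermediate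
8 | 2-[(3S)-8-(benzyloxy)-6-bromo-2,2-dimethylchroman-3-yl]-4,4,5,5-tetramethyl-1,3,2-dioxaborolane | CC1(C)Oc2c(OCc3ccccc3)cc(Br)cc2C[C@@H]1B4OC(C)(C)C(C)(C)O4 | intermediate
9 | (3S)-8-(benzyloxy)-6-bromo-2,2-dimethylchroman-3-ol | CC1(C)Oc2c(OCc3ccccc3)cc(Br)cc2C[C@@H]1O | intermediate
10 | [(3S)-8-(benzyloxy)-3-hydroxy-2,2-dimethylchroman-6-yl]boronic acid | CC1(C)Oc2c(OCc3ccccc3)cc(B(O)O)cc2C[C@@H]1O | intermediate
11 | 2,4,6-trihydroxyacetophenone | CC(=O)c1c(O)cc(O)cc1O | starting material
12 | 1-[2,4-bis(benzyloxy)-6-hydroxyphenyl]ethan-1-one | CC(=O)c1c(O)cc(OCc2ccccc2)cc1OCc1ccccc1 | intermediate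
13 | (E)-1-[2,4-bis(benzyloxy)-6-hydroxyphenyl]-3-(dimethylamino)prop-2-en-1-one (formed in situ) | CN(C)/C=C/C(=O)c1c(O)cc(OCc2ccccc2)cc1OCc1ccccc1 | intermediate
14 | 5,7-bis(benzyloxy)-4H-chromen-4-one | O=c1ccoc2cc(OCc3ccccc3)cc(OCc3ccccc3)c12 | intermediate
15 | (2S)-5,7-bis(benzyloxy)-2-[(3S)-8-(benzyloxy)-3-hydroxy-2,2-dimethylchroman-6-yl]chroman-4-one | CC1(C)Oc2c(OCc3ccccc3)cc([C@@H]3CC(=O)c4c(OCc5ccccc5)cc(OCc5ccccc5)cc4O3)cc2C[C@@H]1O | intermediate
16 | sigmoidin D, (2S)-5,7-dihydroxy-2-[(3S)-3,8-dihydroxy-2,2-dimethylchroman-6-yl]chroman-4-one | CC1(C)Oc2c(O)cc([C@@H]3CC(=O)c4c(O)cc(O)cc4O3)cc2C[C@@H]1O | target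

Total step count: 10. Longest linear sequence: 8 steps (steps 1 to 6, then 9 and 10); the chromone branch (steps 7 and 8) joins at step 9.

Steps most likely to fail

Step 4 (Proposed new method). What may go wrong:
- the electron-poor primary benzylic alcohol may ionise too slowly;
- boron may be lost after C–C bond formation, giving the prenylphenol and then the boron-free chroman;
- the acid may protodeborylate 6;
- facial selectivity may be poor, because the dienophile offers the catalyst no hydrogen-bond donor.

The fallback uses known chemistry, sets out from 4 and returns at 9, so it also bypasses step 5. Addition of 2-methylprop-1-enylmagnesium bromide (3 equiv, THF, 0 °C) to the aldehyde gives the allylic alcohol 2-(benzyloxy)-4-bromo-6-(1-hydroxy-3-methylbut-2-en-1-yl)phenol F1. Warming with a trace of TsOH in toluene causes loss of water and oxa-6π ring closure to 8-(benzyloxy)-6-bromo-2,2-dimethyl-2H-chromene F2. Jacobsen epoxidation with (S,S)-[N,N'-bis(3,5-di-tert-butylsalicylidene)cyclohexane-1,2-diaminato]manganese chloride (trivalent manganese), NaOCl and 4-phenylpyridine N-oxide in CH2Cl2 at 0 °C should give (3S,4S)-8-(benzyloxy)-6-bromo-3,4-epoxy-2,2-dimethylchroman F3; 2,2-dimethylchromenes are a favoured substrate class for this catalyst. LiAlH4 in THF at 0 °C then delivers hydride to the benzylic C4' and leaves the C3'–O bond untouched, giving 9.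

Step 9. What may go wrong:
- addition to the electron-rich 5,7-dialkoxychromone may be sluggish and protodeboronation of 10 may compete;
- base may open ring C and erode the C2 configuration;
- the facial sense may be opposite to the one assumed (then the antipodal diene is used).

The fallback sets out from 9 and 12 and returns at 15. The dilithio species F4, made from 9 as described in the fallback for step 6, is quenched with DMF to give (3S)-8-(benzyloxy)-3-hydroxy-2,2-dimethylchroman-6-carbaldehyde F5. Claisen–Schmidt condensation of F5 with 12 (KOH, EtOH, rt) gives the chalcone (E)-1-[2,4-bis(benzyloxy)-6-hydroxyphenyl]-3-[(3S)-8-(benzyloxy)-3-hydroxy-2,2-dimethylchroman-6-yl]prop-2-en-1-one F6. NaOAc in refluxing EtOH closes ring C by oxa-Michael addition to a mixture of 15 and its C2 epimer (2R)-5,7-bis(benzyloxy)-2-[(3S)-8-(benzyloxy)-3-hydroxy-2,2-dimethylchroman-6-yl]chroman-4-one F7. The two are separated by preparative HPLC on a chiral stationary phase, and F7 is re-equilibrated through F6 and recycled.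

Step 6. What may go wrong: protodebromination or homocoupling during palladium catalysis, or protodeboronation of the electron-rich boronic acid on isolation. The fallback sets out from 9 and returns at 10. Deprotonation and bromine–lithium exchange with n-BuLi (2.2 equiv, THF, −78 °C) give the dilithio species lithium (3S)-8-(benzyloxy)-6-lithio-2,2-dimethylchroman-3-olate F4, which is quenched with B(OiPr)3 and hydrolysed with dilute HCl to 10.

Further compounds
F1 | step 4 | 2-(benzyloxy)-4-bromo-6-(1-hydroxy-3-methylbut-2-en-1-yl)phenol (racemic carbinol) | CC(C)=CC(O)c1cc(Br)cc(OCc2ccccc2)c1O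
F2 | step 4 | 8-(benzyloxy)-6-bromo-2,2-dimethyl-2H-chromene | CC1(C)C=Cc2cc(Br)cc(OCc3ccccc3)c2O1
F3 | step 4 | (3S,4S)-8-(benzyloxy)-6-bromo-3,4-epoxy-2,2-dimethylchroman | CC1(C)Oc2c(OCc3ccccc3)cc(Br)cc2[C@@H]2O[C@H]12
F4 | step 6 | lithium (3S)-8-(benzyloxy)-6-lithio-2,2-dimethylchroman-3-olate | CC1(C)Oc2c(OCc3ccccc3)cc([Li])cc2C[C@@H]1O[Li]
F5 | step 9 | (3S)-8-(benzyloxy)-3-hydroxy-2,2-dimethylchroman-6-carbaldehyde | CC1(C)Oc2c(OCc3ccccc3)cc(C=O)cc2C[C@@H]1O
F6 | step 9 | (E)-1-[2,4-bis(benzyloxy)-6-hydroxyphenyl]-3-[(3S)-8-(benzyloxy)-3-hydroxy-2,2-dimethylchroman-6-yl]prop-2-en-1-one | CC1(C)Oc2c(OCc3ccccc3)cc(/C=C/C(=O)c3c(O)cc(OCc4ccccc4)cc3OCc3ccccc3)cc2C[C@@H]1O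
F7 | step 9 | (2R)-5,7-bis(benzyloxy)-2-[(3S)-8-(benzyloxy)-3-hydroxy-2,2-dimethylchroman-6-yl]chroman-4-one | CC1(C)Oc2c(OCc3ccccc3)cc([C@H]3CC(=O)c4c(OCc5ccccc5)cc(OCc5ccccc5)cc4O3)cc2C[C@@H]1O
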